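**Plan**

- Retrosynthesis: the aldehyde is traced back to a silyl-protected primary allylic alcohol. The C5–CH(CH3)O bond is then cut to an aryl bromide and racemic 1-chloroethyl angelate. The O1–C7a ether bond is cut to an ortho-iodoarene triol, the exocyclic C=CH2 to a ketone, and the C2–C3 bond to an aldol between 5-bromo-2-iodobenzaldehyde and 2,2-dimethyl-1,3-dioxan-5-one.
- Forward: the aldol joins C3 to the whole four-carbon unit (C2 plus side chain). Methylenation and deprotection follow, and a copper-catalysed C–O closure makes the dihydrofuran ring (the benzene ring is bought). After silylation and acetylation, the nickel coupling attaches the ester-bearing carbon to C5; desilylation and oxidation then give the enal.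
- Stereochemistry: C2 and C3 come from the (R)-proline anti-aldol and are carried with retention. The benzylic centre comes from the chiral nickel catalyst (enantioconvergent). The Z alkene comes from angelic acid, which is never esterified onto a hindered alcohol.
- Enabling feature: the carbinol carbon on C5 carries only H, CH3, the ester oxygen and the arene, so it is the carbon of a 1-(acyloxy)ethyl radical stabilised by that oxygen. C5 of the benzene ring (para to O1, flanked by C4–H and C6–H) can hold a bromide. One event therefore brings the C–C bond, the last stereocentre and the isomerisation-prone Z ester.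

Key step: step 8

Assumption: 5-bromo-2-iodobenzaldehyde and 1-chloroethyl chlorosulfate are taken as purchasable, and the ligand enantiomer that delivers the (R)-ester in step 8 is assigned by a model coupling of 12 with a simple 4-alkoxyphenyl bromide.

**Route**

Step 1
Reactants: 1 5-bromo-2-iodobenzaldehyde; 2 2,2-dimethyl-1,3-dioxan-5-one
Product: 3 (4R)-4-[(R)-(5-bromo-2-iodophenyl)(hydroxy)methyl]-2,2-dimethyl-1,3-dioxan-5-one
Conditions: (R)-proline (30 mol %), DMF, 4 °C
Reagents that add atoms: none
Why: Proline-catalysed direct asymmetric aldol addition (enamine catalysis, established for this dioxanone as a dihydroxyacetone equivalent), in which the ring-locked (E)-enamine adds to the aldehyde through a hydrogen-bonded chair-like transition state, should set C4 (R) and the carbinol carbon (R) together as the anti-aldol, any syn isomer being removed by chromatography.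

Step 2
Reactants: 3 (4R)-4-[(R)-(5-bromo-2-iodophenyl)(hydroxy)methyl]-2,2-dimethyl-1,3-dioxan-5-one
Product: 4 (4R)-4-[(R)-(5-bromo-2-iodophenyl)(triethylsilyloxy)methyl]-2,2-dimethyl-1,3-dioxan-5-one
Conditions: TESCl, imidazole, DMAP (cat.), CH2Cl2, 0 °C
Reagents that add atoms: chlorotriethylsilane, CC[Si](Cl)(CC)CC
Why: Standard silyl ether protection of the secondary alcohol under mild base should block retro-aldol and alkoxide formation in the olefination without touching either stereocentre.

Step 3
Reactants: 4 (4R)-4-[(R)-(5-bromo-2-iodophenyl)(triethylsilyloxy)methyl]-2,2-dimethyl-1,3-dioxan-5-one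
Product: 5 (4S)-4-[(R)-(5-bromo-2-iodophenyl)(triethylsilyloxy)methyl]-2,2-dimethyl-5-methylidene-1,3-dioxane
Conditions: Ph3PCH3Br, KOtBu, THF, 0 °C; then 4, −20 °C to rt
Reagents that add atoms: methyltriphenylphosphonium bromide, C[P+](c1ccccc1)(c1ccccc1)c1ccccc1.[Br-]
Why: Wittig methylenation with the non-stabilised ylide, routine for cyclic ketones with α-alkoxy stereocentres, should turn the ketone into the 1,1-disubstituted alkene of the future C2 side chain, with low temperature keeping C4 from enolising (the descriptor changes only through priorities).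

Step 4
Reactants: 5 (4S)-4-[(R)-(5-bromo-2-iodophenyl)(triethylsilyloxy)methyl]-2,2-dimethyl-5-methylidene-1,3-dioxane
Product: 6 (1R,2S)-1-(5-bromo-2-iodophenyl)-3-methylidenebutane-1,2,4-triol
Conditions: 2 M aq. HCl, THF, rt
Reagents that add atoms: none
Why: Acid-catalysed acetal hydrolysis and silyl ether cleavage in one operation should free all three hydroxyl groups, and since the arene bears no oxygen yet the benzylic carbinol should not ionise.

Step 5
Reactants: 6 (1R,2S)-1-(5-bromo-2-iodophenyl)-3-methylidenebutane-1,2,4-triol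
Product: 7 (2S,3R)-5-bromo-2-(3-hydroxyprop-1-en-2-yl)-2,3-dihydro-1-benzofuran-3-ol
Conditions: CuI (10 mol %), 1,10-phenanthroline (20 mol %), Cs2CO3, 1,4-dioxane, 90 °C
Reagents that add atoms: none
Why: Copper-catalysed intramolecular Ullmann-type O-arylation of the secondary C2 alkoxide at the ortho C–I bond should close the dihydrofuran ring with retention at C2 and C3 (no bond to either centre is broken), the five-membered closure outrunning the seven-membered one through the primary hydroxyl and C–I reacting before C–Br.

Step 6
Reactants: 7 (2S,3R)-5-bromo-2-(3-hydroxyprop-1-en-2-yl)-2,3-dihydro-1-benzofuran-3-ol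
Product: 9 (2S,3R)-5-bromo-2-[3-(tert-butyldimethylsilyloxy)prop-1-en-2-yl]-2,3-dihydro-1-benzofuran-3-yl acetate, via primary TBS ether 8 (not isolated)
Conditions: TBSCl (1.05 equiv), imidazole, CH2Cl2, −20 to 0 °C; then Ac2O, pyridine, DMAP (cat.), 0 °C to rt
Reagents that add atoms: tert-butyldimethylsilyl chloride, CC(C)(C)[Si](C)(C)Cl; acetic anhydride, CC(=O)OC(C)=O
Why: Chemoselective silylation of the unhindered primary allylic hydroxyl, followed in the same flask by DMAP-catalysed acetylation of the remaining secondary benzylic hydroxyl (standard protection and esterification), should mask the future aldehyde and install the C3 acetate.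

Step 7
Reactants: 10 angelic acid, (2Z)-2-methylbut-2-enoic acid; 11 1-chloroethyl chlorosulfate
Product: 12 racemic 1-chloroethyl (2Z)-2-methylbut-2-enoate
Conditions: NaHCO3, Bu4NHSO4 (cat.), CH2Cl2/H2O, 0 °C to rt
Reagents that add atoms: none
Why: Phase-transfer O-alkylation of the carboxylate by the chlorosulfate (chlorosulfate leaves in preference to chloride, the known preparation of 1-chloroalkyl esters) should give the α-chloro ester without an acyl chloride or heating, so the Z alkene should not isomerise.

Step 8
Reactants: 9 (2S,3R)-5-bromo-2-[3-(tert-butyldimethylsilyloxy)prop-1-en-2-yl]-2,3-dihydro-1-benzofuran-3-yl acetate; 12 racemic 1-chloroethyl (2Z)-2-methylbut-2-enoate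
Product: 13 (1R)-1-[(2S,3R)-3-(acetyloxy)-2-[3-(tert-butyldimethylsilyloxy)prop-1-en-2-yl]-2,3-dihydro-1-benzofuran-5-yl]ethyl (2Z)-2-methylbut-2-enoate
Conditions: NiBr2(dme) (10 mol %), chiral 4,4'-di(heptan-4-yl)-2,2'-bis(oxazoline) ligand (12 mol %), Mn powder, NaI, DMA, 5 °C
Reagents that add atoms: none
Why: Proposed new method: zerovalent nickel bound to the chiral bis(oxazoline) should insert into the C5–Br bond of 9, while a monovalent nickel species abstracts chlorine from racemic 12 to give the planar 1-(angeloyloxy)ethyl radical, which is captured at the aryl nickel centre and released by reductive elimination from trivalent nickel to form the C5–C(benzylic) bond, Mn closing the cycle. The closest known reaction types are the enantioconvergent nickel-catalysed couplings of racemic 1-haloalkyl esters with alkylzinc reagents and the nickel-catalysed asymmetric reductive cross-electrophile couplings of aryl halides with secondary benzylic chlorides or α-chloro nitriles; the proposal joins the electrophile class of the former to the aryl partner and reductant of the latter. No ring is closed. The new benzylic stereocentre (R) is set by the chiral ligand in radical capture and reductive elimination, both enantiomers of 12 converging through the same radical, and the remote C2 and C3 centres should not override the catalyst. The step needs cross-coupling over homocoupling (excess 12, iodide exchange to pace radical formation), reaction at C–Br before the benzylic C3–OAc and the allylic C2–O1 bond (oxidative addition to the aryl bromide is the fastest), and no radical addition to the side chain, which is secured by carrying the enal as the silyl ether of an unactivated 1,1-disubstituted alkene; the Z ester is delivered intact because no acylation of the hindered carbinol is ever needed.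

Step 9
Reactants: 13 (1R)-1-[(2S,3R)-3-(acetyloxy)-2-[3-(tert-butyldimethylsilyloxy)prop-1-en-2-yl]-2,3-dihydro-1-benzofuran-5-yl]ethyl (2Z)-2-methylbut-2-enoate
Product: 14 (1R)-1-[(2S,3R)-3-(acetyloxy)-2-(3-hydroxyprop-1-en-2-yl)-2,3-dihydro-1-benzofuran-5-yl]ethyl (2Z)-2-methylbut-2-enoate
Conditions: HF·pyridine, pyridine, THF, 0 °C
Reagents that add atoms: none
Why: Fluoride-mediated cleavage of the primary silyl ether in a pyridine-buffered medium (standard desilylation) should leave both benzylic esters intact because the conditions are neither basic nor strongly acidic.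

Step 10
Reactants: 14 (1R)-1-[(2S,3R)-3-(acetyloxy)-2-(3-hydroxyprop-1-en-2-yl)-2,3-dihydro-1-benzofuran-5-yl]ethyl (2Z)-2-methylbut-2-enoate
Product: 15 (1R)-1-[(2S,3R)-3-(acetyloxy)-2-(3-oxoprop-1-en-2-yl)-2,3-dihydro-1-benzofuran-5-yl]ethyl (2Z)-2-methylbut-2-enoate
Conditions: MnO2 (activated), CH2Cl2, rt
Reagents that add atoms: none
Why: Chemoselective MnO2 oxidation of the primary allylic alcohol should give the 2-substituted acrolein under neutral conditions, with no other free hydroxyl present and no stereocentre affected.

**Compound list**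

1 | 5-bromo-2-iodobenzaldehyde | O=Cc1cc(Br)ccc1I | starting material
2 | 2,2-dimethyl-1,3-dioxan-5-one | CC1(C)OCC(=O)CO1 | starting material
3 | (4R)-4-[(R)-(5-bromo-2-iodophenyl)(hydroxy)methyl]-2,2-dimethyl-1,3-dioxan-5-one | CC1(C)OCC(=O)[C@H](O1)[C@H](O)c1cc(Br)ccc1I | intermediate
4 | (4R)-4-[(R)-(5-bromo-2-iodophenyl)(triethylsilyloxy)methyl]-2,2-dimethyl-1,3-dioxan-5-one | CC1(C)OCC(=O)[C@H](O1)[C@H](O[Si](CC)(CC)CC)c1cc(Br)ccc1I | intermediate
5 | (4S)-4-[(R)-(5-bromo-2-iodophenyl)(triethylsilyloxy)methyl]-2,2-dimethyl-5-methylidene-1,3-dioxane | CC1(C)OCC(=C)[C@H](O1)[C@H](O[Si](CC)(CC)CC)c1cc(Br)ccc1I | intermediate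
6 | (1R,2S)-1-(5-bromo-2-iodophenyl)-3-methylidenebutane-1,2,4-triol | OCC(=C)[C@H](O)[C@H](O)c1cc(Br)ccc1I | intermediate
7 | (2S,3R)-5-bromo-2-(3-hydroxyprop-1-en-2-yl)-2,3-dihydro-1-benzofuran-3-ol | C=C(CO)[C@@H]1Oc2ccc(Br)cc2[C@H]1O | intermediate
8 | (2S,3R)-5-bromo-2-[3-(tert-butyldimethylsilyloxy)prop-1-en-2-yl]-2,3-dihydro-1-benzofuran-3-ol | C=C(CO[Si](C)(C)C(C)(C)C)[C@@H]1Oc2ccc(Br)cc2[C@H]1O | intermediate
9 | (2S,3R)-5-bromo-2-[3-(tert-butyldimethylsilyloxy)prop-1-en-2-yl]-2,3-dihydro-1-benzofuran-3-yl acetate | C=C(CO[Si](C)(C)C(C)(C)C)[C@@H]1Oc2ccc(Br)cc2[C@H]1OC(C)=O | intermediate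
10 | angelic acid, (2Z)-2-methylbut-2-enoic acid | C/C=C(/C)C(=O)O | starting material
11 | 1-chloroethyl chlorosulfate | CC(Cl)OS(=O)(=O)Cl | starting material
12 | racemic 1-chloroethyl (2Z)-2-methylbut-2-enoate | CC(Cl)OC(=O)/C(C)=C\C | intermediate
13 | (1R)-1-[(2S,3R)-3-(acetyloxy)-2-[3-(tert-butyldimethylsilyloxy)prop-1-en-2-yl]-2,3-dihydro-1-benzofuran-5-yl]ethyl (2Z)-2-methylbut-2-enoate | C=C(CO[Si](C)(C)C(C)(C)C)[C@@H]1Oc2ccc([C@@H](C)OC(=O)/C(C)=C\C)cc2[C@H]1OC(C)=O | intermediate
14 | (1R)-1-[(2S,3R)-3-(acetyloxy)-2-(3-hydroxyprop-1-en-2-yl)-2,3-dihydro-1-benzofuran-5-yl]ethyl (2Z)-2-methylbut-2-enoate | C=C(CO)[C@@H]1Oc2ccc([C@@H](C)OC(=O)/C(C)=C\C)cc2[C@H]1OC(C)=O | intermediate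
15 | (1R)-1-[(2S,3R)-3-(acetyloxy)-2-(3-oxoprop-1-en-2-yl)-2,3-dihydro-1-benzofuran-5-yl]ethyl (2Z)-2-methylbut-2-enoate | C=C(C=O)[C@@H]1Oc2ccc([C@@H](C)OC(=O)/C(C)=C\C)cc2[C@H]1OC(C)=O | target

**Count and risks**

Total step count: 10. Longest linear sequence: 9 steps (steps 1 to 6, then 8 to 10); step 7 makes the second coupling partner.

Steps most likely to fail:

1. Step 8 (proposed new method). The 1-(acyloxy)ethyl radical may dimerise or be reduced faster than it is captured at nickel. The aryl bromide may homocouple. Facial discrimination may be poor because the radical carries only a methyl group and an ester oxygen. Zerovalent nickel may also open the allylic C2–O1 bond.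
 Fallback in known chemistry, setting out from 9 and coming back at 13: Stille coupling of 9 with tributyl(1-ethoxyvinyl)stannane (Pd2(dba)3, P(t-Bu)3, CsF, dioxane, 50 °C) should give the aryl enol ether (2S,3R)-2-[3-(tert-butyldimethylsilyloxy)prop-1-en-2-yl]-5-(1-ethoxyethenyl)-2,3-dihydro-1-benzofuran-3-yl acetate F1. Brief treatment with dilute aqueous HCl in THF at 0 °C should hydrolyse it to the methyl ketone (2S,3R)-5-acetyl-2-[3-(tert-butyldimethylsilyloxy)prop-1-en-2-yl]-2,3-dihydro-1-benzofuran-3-yl acetate F2. Asymmetric transfer hydrogenation with RuCl(p-cymene)[(R,R)-TsDPEN] in HCO2H/Et3N should reduce only the ketone and give the carbinol (2S,3R)-2-[3-(tert-butyldimethylsilyloxy)prop-1-en-2-yl]-5-[(1R)-1-hydroxyethyl]-2,3-dihydro-1-benzofuran-3-yl acetate F3. Yamaguchi esterification with angelic acid 10 (2,4,6-trichlorobenzoyl chloride, Et3N, toluene, then F3, 80 °C) should then give 13, after which steps 9 and 10 follow unchanged.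

2. Step 5. The primary alkoxide may be arylated in competition (seven-membered ether). The 1,3-diol unit may chelate copper and slow turnover. Intermolecular etherification at the C–Br bond is also possible.
 Fallback, setting out from 6 and coming back at 8: the order of protection and ring closure is reversed so that only one hydroxyl can reach the C–I bond. Selective silylation of the primary hydroxyl of 6 (TBSCl, imidazole, CH2Cl2, −20 °C) should give (1R,2S)-1-(5-bromo-2-iodophenyl)-4-(tert-butyldimethylsilyloxy)-3-methylidenebutane-1,2-diol F4. Its closure with CuI, 1,10-phenanthroline and Cs2CO3 can then form only the five-membered ring and should give 8, which is acetylated as in the second half of step 6 to give 9.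

3. Step 3. The basic ylide may enolise the α-alkoxy ketone, with loss of the C4 configuration, or trigger β-elimination of the silyloxy group.
 Fallback, setting out from 4 and coming back at 5: the carbon is added as a non-basic nucleophile and the alkene is formed in a separate elimination. The organocerium reagent from Me3SiCH2Li and CeCl3 (THF, −78 °C) should add to the ketone of 4 to give the β-hydroxysilane (4R)-4-[(R)-(5-bromo-2-iodophenyl)(triethylsilyloxy)methyl]-2,2-dimethyl-5-[(trimethylsilyl)methyl]-1,3-dioxan-5-ol F5 (either C5 epimer serves). Peterson elimination with KH in THF should then give 5.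

Further compounds
F1 | step 8 | (2S,3R)-2-[3-(tert-butyldimethylsilyloxy)prop-1-en-2-yl]-5-(1-ethoxyethenyl)-2,3-dihydro-1-benzofuran-3-yl acetate | C=C(CO[Si](C)(C)C(C)(C)C)[C@@H]1Oc2ccc(C(=C)OCC)cc2[C@H]1OC(C)=O
F2 | step 8 | (2S,3R)-5-acetyl-2-[3-(tert-butyldimethylsilyloxy)prop-1-en-2-yl]-2,3-dihydro-1-benzofuran-3-yl acetate | C=C(CO[Si](C)(C)C(C)(C)C)[C@@H]1Oc2ccc(C(C)=O)cc2[C@H]1OC(C)=O
F3 | step 8 | (2S,3R)-2-[3-(tert-butyldimethylsilyloxy)prop-1-en-2-yl]-5-[(1R)-1-hydroxyethyl]-2,3-dihydro-1-benzofuran-3-yl acetate | C=C(CO[Si](C)(C)C(C)(C)C)[C@@H]1Oc2ccc([C@@H](C)O)cc2[C@H]1OC(C)=O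
F4 | step 5 | (1R,2S)-1-(5-bromo-2-iodophenyl)-4-(tert-butyldimethylsilyloxy)-3-methylidenebutane-1,2-diol | CC(C)(C)[Si](C)(C)OCC(=C)[C@H](O)[C@H](O)c1cc(Br)ccc1I
F5 | step 3 | (4R)-4-[(R)-(5-bromo-2-iodophenyl)(triethylsilyloxy)methyl]-2,2-dimethyl-5-[(trimethylsilyl)methyl]-1,3-dioxan-5-ol | CC1(C)OCC(O)(C[Si](C)(C)C)[C@H](O1)[C@H](O[Si](CC)(CC)CC)c1cc(Br)ccc1I
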